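**Retrosynthetic overview**

1. Locants (spiro[5.5]undecane numbering of the target): ring B = C1–C5 (C2 = CHBr, C3 = C(OH)Me), spiro carbon C6, ring A = C7–C11 (C7 = C(Me)=, C8 = =CH, C9 = CH2, C10 = CHBr, C11 = CMe2). Target 18 ⇐ C10 ketone 15 (catalyst-controlled reduction, then bromide by inversion) ⇐ C10 carbinol 14.
2. Ring A is disconnected at C7=C8 and C9–C10 together: the C8–C9 pair is vinyltriphenylphosphonium bromide 11, joined in one pot to the O–CH2 carbon (future C10, as a radical) and the acetyl carbon (future C7, by Wittig closure) of keto alcohol 10.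
3. Feature that allows this: in ring A, C7 and C10 stand 1,4 to each other across C6 and C11, both fully substituted. The γ-hydroxy ketone 10 therefore cannot enolise or eliminate between its two reacting carbons, the alkene can form only at C7=C8, and 10 is simply the MeLi adduct of a γ-lactone.
4. Ring B stereocentres C2 and C3 ⇐ bromolactonisation of the carboxylate on C6, which ties the C3–O bond to the carboxyl face and puts Br anti at C2; C6 ⇐ enantioselective Diels–Alder reaction of isoprene 3 with methylene lactone 2 (from ketopantolactone 1).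
5. Order of ring formation: temporary γ-lactone ring (present in 1), ring B (step 2), ring A (step 6).

Key step: step 6

Remark: in step 2, the catalyst enantiomer that furnishes (5S)-4 is the one used.

**Route**

Step 1
Reactants: 1 ketopantolactone (4,4-dimethyldihydrofuran-2,3-dione)
Product: 2 4,4-dimethyl-3-methylenedihydrofuran-2(3H)-one
Conditions: Ph3PCH3Br, KOtBu, THF, 0 °C to rt
Reagents that add atoms: methyltriphenylphosphonium bromide, C[P+](c1ccccc1)(c1ccccc1)c1ccccc1.[Br-]
Why: Wittig methylenation: only the ketone carbonyl of the non-enolisable α-keto lactone is electrophilic enough for the ylide at 0 °C, and no stereocentre is formed.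

Step 2
Reactants: 2 4,4-dimethyl-3-methylenedihydrofuran-2(3H)-one; 3 isoprene (2-methylbuta-1,3-diene)
Product: 4 (5S)-4,4,8-trimethyl-2-oxaspiro[4.5]dec-7-en-1-one
Conditions: o-tolyl-CBS-oxazaborolidine (10 mol%, enantiomer giving 5S), AlBr3 (8 mol%), CH2Cl2, −40 °C
Reagents that add atoms: none
Why: Enantioselective Diels–Alder reaction under chiral Lewis acid catalysis: coordination of the lactone carbonyl to the cationic boron centre activates the locked s-cis exocyclic dienophile, isoprene adds with para orientation (its CH2 next to C–Me bonds to the exocyclic CH2), and the catalyst shields one face of the flat dienophile, so that the spiro carbon, the only stereocentre, is set by the catalyst as (S).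

Step 3
Reactants: 4 (5S)-4,4,8-trimethyl-2-oxaspiro[4.5]dec-7-en-1-one
Product: 7 (5S,7R,8R)-7-bromo-8-hydroxy-4,4,8-trimethyl-2-oxaspiro[4.5]decan-1-one, via sodium hydroxy carboxylate 5 (not isolated), via bridged bromolactone 6 (not isolated)
Conditions: NaOH (1.0 equiv), THF/H2O, 50 °C; NBS, 0 °C; then 1 M HCl, rt
Reagents that add atoms: sodium hydroxide, [Na+].[OH-]; N-bromosuccinimide, O=C1CCC(=O)N1Br
Why: Lactone saponification followed by Markovnikov bromolactonisation and acyl transfer: the carboxylate on the spiro carbon can reach the methyl-bearing alkene carbon only across its own face of the ring, so the new C–O bond is cis to the carboxyl carbon and bromine enters anti at the neighbouring CH, which fixes both new stereocentres relative to the spiro carbon, and under acid the primary hydroxyl then takes the acyl group back to give the unstrained γ-lactone and free the tertiary alcohol.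

Step 4
Reactants: 7 (5S,7R,8R)-7-bromo-8-hydroxy-4,4,8-trimethyl-2-oxaspiro[4.5]decan-1-one
Product: 8 (5S,7R,8R)-7-bromo-4,4,8-trimethyl-8-[(triethylsilyl)oxy]-2-oxaspiro[4.5]decan-1-one
Conditions: TESOTf, 2,6-lutidine, CH2Cl2, −40 to 0 °C
Reagents that add atoms: triethylsilyl trifluoromethanesulfonate, CC[Si](CC)(CC)OS(=O)(=O)C(F)(F)F
Why: Silylation of a hindered tertiary alcohol with a silyl triflate and a non-nucleophilic base; no stereocentre is affected and the base is too weak to close an epoxide.

Step 5
Reactants: 8 (5S,7R,8R)-7-bromo-4,4,8-trimethyl-8-[(triethylsilyl)oxy]-2-oxaspiro[4.5]decan-1-one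
Product: 10 1-[(1S,3R,4R)-3-bromo-1-(1-hydroxy-2-methylpropan-2-yl)-4-methyl-4-[(triethylsilyl)oxy]cyclohexyl]ethan-1-one, via lithium hemiketalate 9 (not isolated)
Conditions: MeLi (1.3 equiv), THF, −78 °C; AcOH, −78 °C
Reagents that add atoms: methyllithium, [Li]C
Why: Addition of an organolithium to a lactone: the hindered carbonyl takes up one methyl group and rests as lithium hemiketalate 9 at −78 °C, so that the ketone appears only on quenching and is not attacked again; the spiro carbon and ring B are untouched.

Step 6
Reactants: 10 1-[(1S,3R,4R)-3-bromo-1-(1-hydroxy-2-methylpropan-2-yl)-4-methyl-4-[(triethylsilyl)oxy]cyclohexyl]ethan-1-one; 11 vinyltriphenylphosphonium bromide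
Product: 14 (2R,3R,6R)-2-bromo-3,7,11,11-tetramethyl-3-[(triethylsilyl)oxy]spiro[5.5]undec-7-en-10-ol as both C10 epimers, via hydroxyalkyl phosphonium bromide 12 (not isolated), via phosphorus ylide 13 (not isolated)
Conditions: [Ir(dF(CF3)ppy)2(dtbbpy)]PF6 (1 mol%), quinuclidine (10 mol%), Bu4N(H2PO4) (25 mol%), MeCN, blue LEDs, rt; then MeCN removed, KOtBu (3 equiv), THF, 0 to 50 °C
Reagents that add atoms: none
Why: Proposed new method: the excited trivalent iridium photocatalyst oxidises quinuclidine, whose radical cation abstracts a hydrogen atom from the O-bearing CH2 of 10 (open form or cyclic hemiketal), the nucleophilic α-oxy radical adds to the CH2 terminus of 11 to make the C9–C10 bond, divalent iridium reduces the α-phosphonio radical to an ylide that quinuclidinium protonates to salt 12, and KOtBu then returns ylide 13, which olefinates the methyl ketone intramolecularly to make C7=C8 with loss of Ph3PO. The closest known reaction types are photoredox radical addition to vinylphosphonium salts with radical–polar crossover to an ylide and Wittig trapping (three-component olefination), photoredox/hydrogen-atom-transfer α-C–H alkylation of alcohols with electron-poor alkenes, and annulations of vinylphosphonium salts that end in an intramolecular Wittig reaction; new here is their union on a γ-hydroxy ketone. Ring A is closed in the Wittig stage as a six-membered ring by attack of the ylide carbon C8 on the exocyclic ketone carbon C7 (oxaphosphetane formation and collapse), the C9–C10 bond having been made intermolecularly. The one new stereocentre, C10, arises in the radical addition without control and is expected as a mixture of epimers, which is why it is erased in step 7 and reset in step 8. The step needs site-selective hydrogen abstraction and a single alkene regioisomer: the O–CH2 group is the only hydridic, oxygen-activated C–H in 10 (the silyl ether carbon is fully substituted, the CHBr hydrogen is deactivated), and because C6 and C11 carry no hydrogen the Wittig reaction can place the double bond only at C7=C8.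

Step 7
Reactants: 14 (2R,3R,6R)-2-bromo-3,7,11,11-tetramethyl-3-[(triethylsilyl)oxy]spiro[5.5]undec-7-en-10-ol
Product: 15 (2R,3R,6R)-2-bromo-3,7,11,11-tetramethyl-3-[(triethylsilyl)oxy]spiro[5.5]undec-7-en-10-one
Conditions: Dess–Martin periodinane, CH2Cl2, 0 °C to rt
Reagents that add atoms: none
Why: Dess–Martin oxidation: a non-basic oxidant converts both C10 epimers into one ketone and should leave the β,γ-double bond in place.

Step 8
Reactants: 15 (2R,3R,6R)-2-bromo-3,7,11,11-tetramethyl-3-[(triethylsilyl)oxy]spiro[5.5]undec-7-en-10-one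
Product: 16 (2R,3R,6R,10R)-2-bromo-3,7,11,11-tetramethyl-3-[(triethylsilyl)oxy]spiro[5.5]undec-7-en-10-ol
Conditions: (S)-2-methyl-CBS-oxazaborolidine (0.5 equiv), catecholborane, toluene, −78 to −40 °C
Reagents that add atoms: none
Why: Corey–Bakshi–Shibata reduction: the carbonyl lies between a fully substituted carbon (large group) and a CH2 (small group), so the (S)-oxazaborolidine delivers hydride to one face and sets C10 as (R) under catalyst control, the distant ring B centres exerting little bias, while catecholborane does not hydroborate the hindered alkene at low temperature.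

Step 9
Reactants: 16 (2R,3R,6R,10R)-2-bromo-3,7,11,11-tetramethyl-3-[(triethylsilyl)oxy]spiro[5.5]undec-7-en-10-ol
Product: 17 triethyl{[(2R,3R,6R,10S)-2,10-dibromo-3,7,11,11-tetramethylspiro[5.5]undec-7-en-3-yl]oxy}silane
Conditions: CBr4, PPh3, toluene, 0 to 80 °C
Reagents that add atoms: tetrabromomethane, BrC(Br)(Br)Br
Why: Appel bromination: the alkoxyphosphonium ion is displaced by bromide in an SN2 reaction, so the (10R)-alcohol gives the (10S)-bromide by inversion; heating is needed because the carbinol carbon is next to the CMe2 carbon.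

Step 10
Reactants: 17 triethyl{[(2R,3R,6R,10S)-2,10-dibromo-3,7,11,11-tetramethylspiro[5.5]undec-7-en-3-yl]oxy}silane
Product: 18 (2R,3R,6R,10S)-2,10-dibromo-3,7,11,11-tetramethylspiro[5.5]undec-7-en-3-ol (target)
Conditions: HF·pyridine, THF, 0 °C to rt
Reagents that add atoms: none
Why: Acidic fluoride cleavage of the triethylsilyl ether: no alkoxide is formed, so the trans-bromohydrin cannot close to an epoxide, and both C–Br bonds and the alkene are inert to HF·pyridine at this temperature.

**Compound list**

1 | ketopantolactone (4,4-dimethyldihydrofuran-2,3-dione) | CC1(C)COC(=O)C1=O | starting material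
2 | 4,4-dimethyl-3-methylenedihydrofuran-2(3H)-one | C=C1C(=O)OCC1(C)C | intermediate
3 | isoprene (2-methylbuta-1,3-diene) | C=CC(C)=C | starting material
4 | (5S)-4,4,8-trimethyl-2-oxaspiro[4.5]dec-7-en-1-one | CC1=CC[C@]2(CC1)C(=O)OCC2(C)C | intermediate
5 | sodium (1S)-1-(1-hydroxy-2-methylpropan-2-yl)-4-methylcyclohex-3-ene-1-carboxylate | CC1=CC[C@](CC1)(C(=O)[O-])C(C)(C)CO.[Na+] | intermediate
6 | (1R,4S,6R)-6-bromo-4-(1-hydroxy-2-methylpropan-2-yl)-1-methyl-2-oxabicyclo[2.2.2]octan-3-one | OCC(C)(C)[C@@]12CC[C@@](C)(OC1=O)[C@H](Br)C2 | intermediate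
7 | (5S,7R,8R)-7-bromo-8-hydroxy-4,4,8-trimethyl-2-oxaspiro[4.5]decan-1-one | O=C1OCC(C)(C)[C@@]12CC[C@@](C)(O)[C@H](Br)C2 | intermediate
8 | (5S,7R,8R)-7-bromo-4,4,8-trimethyl-8-[(triethylsilyl)oxy]-2-oxaspiro[4.5]decan-1-one | O=C1OCC(C)(C)[C@@]12CC[C@@](C)(O[Si](CC)(CC)CC)[C@H](Br)C2 | intermediate
9 | lithium (5S,7R,8R)-7-bromo-1,4,4,8-tetramethyl-8-[(triethylsilyl)oxy]-2-oxaspiro[4.5]decan-1-olate (C1 epimers) | [Li+].CC1([O-])OCC(C)(C)[C@@]12CC[C@@](C)(O[Si](CC)(CC)CC)[C@H](Br)C2 | intermediate
10 | 1-[(1S,3R,4R)-3-bromo-1-(1-hydroxy-2-methylpropan-2-yl)-4-methyl-4-[(triethylsilyl)oxy]cyclohexyl]ethan-1-one | OCC(C)(C)[C@]1(C(C)=O)CC[C@@](C)(O[Si](CC)(CC)CC)[C@H](Br)C1 | intermediate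
11 | vinyltriphenylphosphonium bromide | C=C[P+](c1ccccc1)(c1ccccc1)c1ccccc1.[Br-] | starting material
12 | {4-[(1S,3R,4R)-1-acetyl-3-bromo-4-methyl-4-[(triethylsilyl)oxy]cyclohexyl]-3-hydroxy-4-methylpentyl}triphenylphosphonium bromide (carbinol epimers) | [Br-].OC(CC[P+](c1ccccc1)(c1ccccc1)c1ccccc1)C(C)(C)[C@]1(C(C)=O)CC[C@@](C)(O[Si](CC)(CC)CC)[C@H](Br)C1 | intermediate
13 | {4-[(1S,3R,4R)-1-acetyl-3-bromo-4-methyl-4-[(triethylsilyl)oxy]cyclohexyl]-3-hydroxy-4-methylpentylidene}triphenylphosphorane (carbinol epimers) | OC(CC=P(c1ccccc1)(c1ccccc1)c1ccccc1)C(C)(C)[C@]1(C(C)=O)CC[C@@](C)(O[Si](CC)(CC)CC)[C@H](Br)C1 | intermediate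
14 | (2R,3R,6R)-2-bromo-3,7,11,11-tetramethyl-3-[(triethylsilyl)oxy]spiro[5.5]undec-7-en-10-ol (both C10 epimers) | CC1=CCC(O)C(C)(C)[C@@]12CC[C@@](C)(O[Si](CC)(CC)CC)[C@H](Br)C2 | intermediate
15 | (2R,3R,6R)-2-bromo-3,7,11,11-tetramethyl-3-[(triethylsilyl)oxy]spiro[5.5]undec-7-en-10-one | CC1=CCC(=O)C(C)(C)[C@@]12CC[C@@](C)(O[Si](CC)(CC)CC)[C@H](Br)C2 | intermediate
16 | (2R,3R,6R,10R)-2-bromo-3,7,11,11-tetramethyl-3-[(triethylsilyl)oxy]spiro[5.5]undec-7-en-10-ol | CC1=CC[C@@H](O)C(C)(C)[C@@]12CC[C@@](C)(O[Si](CC)(CC)CC)[C@H](Br)C2 | intermediate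
17 | triethyl{[(2R,3R,6R,10S)-2,10-dibromo-3,7,11,11-tetramethylspiro[5.5]undec-7-en-3-yl]oxy}silane | CC1=CC[C@H](Br)C(C)(C)[C@@]12CC[C@@](C)(O[Si](CC)(CC)CC)[C@H](Br)C2 | intermediate
18 | (2R,3R,6R,10S)-2,10-dibromo-3,7,11,11-tetramethylspiro[5.5]undec-7-en-3-ol | CC1=CC[C@H](Br)C(C)(C)[C@@]12CC[C@@](C)(O)[C@H](Br)C2 | target

**Step count and risks**

Total step count: 10. Longest linear sequence: 10 steps (1 → 2 → 4 → 7 → 8 → 10 → 14 → 15 → 16 → 17 → 18).

Steps most likely to fail:

1. Step 6 (proposed new method). Hydrogen abstraction may be slow on the cyclic hemiketal form of 10, the radical may be returned to C–H before it adds, and in the base stage proton transfer or cyclic alkoxyphosphorane formation may outrun Wittig closure onto the hindered ketone. The fallback uses known chemistry and makes the two bonds in separate steps. It sets out from 10: methylenation of the ketone with Cp2TiMe2 (toluene, 65 °C) should give isopropenyl alcohol F1; Dess–Martin oxidation should give aldehyde F2; addition of allylmagnesium bromide (THF, −78 °C) should give homoallylic alcohol F3 as both carbinol epimers; ring-closing metathesis with the second-generation Hoveyda–Grubbs catalyst (toluene, 80 °C) with loss of ethylene comes back to the route at 14.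

2. Step 2. Face discrimination by the catalyst may be weak, cycloaddition at the hindered α-carbon may be slow, and para regioselectivity may erode if the temperature has to be raised. The fallback sets out from 2 and 3: an EtAlCl2-promoted Diels–Alder reaction (CH2Cl2, −20 °C) should give racemic spirolactone F4; ring opening with (S)-1-phenylethylamine and AlMe3 should give two diastereomeric hydroxy amides, from which hydroxy amide F5 is separated by crystallisation or chromatography; acid-induced relactonisation (TsOH, toluene, 80 °C) releases the amine and comes back to the route at 4.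

3. Step 9. The alkoxyphosphonium intermediate may ionise instead of undergoing SN2 attack, leading to 1,2-methyl shift, participation of the homoallylic double bond or elimination, and so to loss of inversion. The fallback sets out from 16: sulfonylation with Tf2O and pyridine (CH2Cl2, −40 °C) should give triflate F6, a discrete and far better leaving group, which is displaced by Bu4NBr in toluene at 0 °C to rt with inversion and comes back to the route at 17.

Further compounds
F1 | step 6 | 2-[(1R,3R,4R)-3-bromo-4-methyl-1-(prop-1-en-2-yl)-4-[(triethylsilyl)oxy]cyclohexyl]-2-methylpropan-1-ol | OCC(C)(C)[C@]1(C(C)=C)CC[C@@](C)(O[Si](CC)(CC)CC)[C@H](Br)C1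
F2 | step 6 | 2-[(1R,3R,4R)-3-bromo-4-methyl-1-(prop-1-en-2-yl)-4-[(triethylsilyl)oxy]cyclohexyl]-2-methylpropanal | O=CC(C)(C)[C@]1(C(C)=C)CC[C@@](C)(O[Si](CC)(CC)CC)[C@H](Br)C1
F3 | step 6 | 2-[(1R,3R,4R)-3-bromo-4-methyl-1-(prop-1-en-2-yl)-4-[(triethylsilyl)oxy]cyclohexyl]-2-methylhex-5-en-3-ol (C3 epimers) | C=CCC(O)C(C)(C)[C@]1(C(C)=C)CC[C@@](C)(O[Si](CC)(CC)CC)[C@H](Br)C1
F4 | step 2 | racemic 4,4,8-trimethyl-2-oxaspiro[4.5]dec-7-en-1-one | CC1=CCC2(CC1)C(=O)OCC2(C)C
F5 | step 2 | (1S)-1-(1-hydroxy-2-methylpropan-2-yl)-4-methyl-N-[(1S)-1-phenylethyl]cyclohex-3-ene-1-carboxamide | CC1=CC[C@](CC1)(C(=O)N[C@@H](C)c1ccccc1)C(C)(C)CO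
F6 | step 9 | (2R,3R,6R,10R)-2-bromo-3,7,11,11-tetramethyl-3-[(triethylsilyl)oxy]spiro[5.5]undec-7-en-10-yl trifluoromethanesulfonate | CC1=CC[C@@H](OS(=O)(=O)C(F)(F)F)C(C)(C)[C@@]12CC[C@@](C)(O[Si](CC)(CC)CC)[C@H](Br)C2
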